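**Strategy**

Everything rests on cutting both bonds of the ring C carbonyl carbon C4: C4a–C4 to the hexasubstituted ring A, and C3–C4 to C3, which carries the methoxy group. One palladium-catalysed carbonylative α-arylation joins a 2-iodoresorcinol diether (C4a), carbon monoxide (C4) and the enolate of a ring B methoxymethyl ketone (C3, C2) to the open-chain 1,3-diketone. The iodide is mirror-symmetric, its two ortho oxygens being the future O1 and C5 hydroxyl, so either may close ring C. All four phenols are carried as methoxymethyl ethers, which direct the iodination, keep the ortho positions small and let one acid treatment unmask the phenols and form the pyranone.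

Key step: step 8

Assumption: the carbon between the two carbonyls of the 1,3-diketone is a formal stereocentre but is freely enolisable. It is carried as the racemate and becomes the sp2 carbon C3 of the flavone; the target has no stereocentre.

**Route**

Step 1
Reactants: 1 1,2,3-trimethoxybenzene
Product: 2 1,5-dibromo-2,3,4-trimethoxybenzene
Conditions: NBS (2.1 equiv), MeCN, 0 °C → rt
Reagents that add atoms: N-bromosuccinimide, O=C1CCC(=O)N1Br
Why: Electrophilic aromatic bromination should stop at the 4,6-dibromide, because C4 and C6 are each ortho to one outer methoxy group and para to the other, whereas C5 is activated only by the twisted central methoxy group.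

Step 2
Reactants: 2 1,5-dibromo-2,3,4-trimethoxybenzene
Product: 4 4,5,6-trimethoxybenzene-1,3-diol, via bis(pinacolboronate) 3 (not isolated)
Conditions: B2pin2 (2.6 equiv), Pd(dppf)Cl2 (5 mol %), KOAc, 1,4-dioxane, 90 °C; then 30 % aq. H2O2, NaOH, THF, 0 °C; Na2S2O3, then pH 4
Reagents that add atoms: hydrogen peroxide, OO
Why: Double Miyaura borylation followed by peroxide oxidation of the aryl boronates (aryl shift from boron to oxygen) should replace each bromine by hydroxyl at the same carbon, and the resorcinol is taken on at once to limit air oxidation.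

Step 3
Reactants: 4 4,5,6-trimethoxybenzene-1,3-diol
Product: 5 1,2,3-trimethoxy-4,6-bis(methoxymethoxy)benzene
Conditions: MOMCl (2.6 equiv), i-Pr2NEt, CH2Cl2, 0 °C → rt
Reagents that add atoms: chloromethyl methyl ether, COCCl
Why: O-Alkylation of both phenols with the reactive α-chloro ether (Williamson-type) gives base-stable acetal ethers that direct the lithiation in step 4 and are removed by acid in step 9.

Step 4
Reactants: 5 1,2,3-trimethoxy-4,6-bis(methoxymethoxy)benzene
Product: 7 2-iodo-4,5,6-trimethoxy-1,3-bis(methoxymethoxy)benzene, via aryllithium 6 (not isolated)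
Conditions: n-BuLi (1.2 equiv), THF, 0 °C; then I2, −78 °C → rt
Reagents that add atoms: iodine, II
Why: Directed ortho-metalation should be clean, since the only ring hydrogen lies between two chelating methoxymethoxy groups, and iodine traps the aryllithium at that carbon.

Step 5
Reactants: 8 methyl 3,5-dihydroxy-4-methoxybenzoate
Product: 9 methyl 4-methoxy-3,5-bis(methoxymethoxy)benzoate
Conditions: MOMCl (2.6 equiv), i-Pr2NEt, CH2Cl2, 0 °C → rt
Reagents that add atoms: chloromethyl methyl ether, COCCl
Why: The same Williamson-type O-alkylation masks both ring B phenols with groups that tolerate the strong bases of steps 6 and 8.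

Step 6
Reactants: 9 methyl 4-methoxy-3,5-bis(methoxymethoxy)benzoate; 10 methyl methoxyacetate (2.5 equiv)
Product: 11 methyl 2-methoxy-3-[4-methoxy-3,5-bis(methoxymethoxy)phenyl]-3-oxopropanoate (racemic)
Conditions: LiN(SiMe3)2 (3.2 equiv), THF, −78 °C → 0 °C; aq. NH4Cl
Reagents that add atoms: none
Why: In this crossed Claisen condensation only 10 can be enolised, its lithium enolate acylates on carbon with the non-enolisable benzoate, and deprotonation of the β-keto ester drives the equilibrium; the new stereocentre is racemic and is removed in step 7.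

Step 7
Reactants: 11 methyl 2-methoxy-3-[4-methoxy-3,5-bis(methoxymethoxy)phenyl]-3-oxopropanoate
Product: 12 2-methoxy-1-[4-methoxy-3,5-bis(methoxymethoxy)phenyl]ethan-1-one
Conditions: LiCl (2 equiv), H2O (2 equiv), DMSO, 130 °C
Reagents that add atoms: none
Why: In this Krapcho dealkoxycarbonylation chloride demethylates the ester by SN2, the β-keto carboxylate loses CO2 and water protonates the enolate, all under neutral conditions that spare the acetal ethers.

Step 8
Reactants: 7 2-iodo-4,5,6-trimethoxy-1,3-bis(methoxymethoxy)benzene; 12 2-methoxy-1-[4-methoxy-3,5-bis(methoxymethoxy)phenyl]ethan-1-one (2 equiv); 13 carbon monoxide (1.5 equiv)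
Product: 14 2-methoxy-1-[4-methoxy-3,5-bis(methoxymethoxy)phenyl]-3-[3,4,5-trimethoxy-2,6-bis(methoxymethoxy)phenyl]propane-1,3-dione (racemic, enolisable)
Conditions: Pd(dba)2 (5 mol %), 1,3-bis(diphenylphosphino)propane (6 mol %), NaN(SiMe3)2 (2.2 equiv), CO (sealed two-chamber vessel), THF, 80 °C; aq. NH4Cl
Reagents that add atoms: none
Why: Zerovalent palladium inserts into the C–I bond of 7, migratory insertion of CO gives a divalent aroylpalladium iodide, the sodium enolate of 12 displaces iodide, and C–C reductive elimination from the carbon-bound acylpalladium enolate forms C3–C4, so that C4a–C4 and C3–C4 are made in one catalytic cycle. The closest known reaction type is the palladium-catalysed carbonylative α-arylation of aryl alkyl ketones with aryl iodides to 1,3-diketones, applied here to an α-methoxy ketone. No ring closes in this step. The carbon between the two carbonyls becomes a stereocentre, but it forms as a racemate in equilibrium with its enols and is flattened to C3 in step 9, so nothing needs to control it. The step needs carbonylative rather than direct arylation and C- rather than O-acylation: the two ortho methoxymethoxy groups of 7 slow direct aryl–enolate reductive elimination while CO insertion moves the crowded ring one atom away from the metal, and bond formation at palladium through the carbon-bound enolate favours the diketone. The second equivalent of enolate turns the product into its unreactive sodium enolate, which prevents a second acylation.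

Step 9
Reactants: 14 2-methoxy-1-[4-methoxy-3,5-bis(methoxymethoxy)phenyl]-3-[3,4,5-trimethoxy-2,6-bis(methoxymethoxy)phenyl]propane-1,3-dione
Product: 17 5,3',5'-trihydroxy-3,6,7,8,4'-pentamethoxyflavone, via tetraphenol diketone 15 (not isolated), via cyclic hemiketal 16 (not isolated)
Conditions: 3 M HCl, MeOH, 60 °C
Reagents that add atoms: none
Why: Acid-catalysed acetal exchange with methanol should free all four phenols, after which either of the two equivalent ring A phenols adds to the ring B ketone (6-exo-trig) and the hemiketal dehydrates to the pyranone, as in the closing stage of a Baker–Venkataraman flavone synthesis, while aryl methyl ethers are inert to HCl in methanol.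

**Compound list**

1 | 1,2,3-trimethoxybenzene | COc1cccc(OC)c1OC | starting material
2 | 1,5-dibromo-2,3,4-trimethoxybenzene | COc1c(Br)cc(Br)c(OC)c1OC | intermediate
3 | 2,2'-(4,5,6-trimethoxy-1,3-phenylene)bis(4,4,5,5-tetramethyl-1,3,2-dioxaborolane) (not isolated) | COc1c(B2OC(C)(C)C(C)(C)O2)cc(B2OC(C)(C)C(C)(C)O2)c(OC)c1OC | intermediate
4 | 4,5,6-trimethoxybenzene-1,3-diol | COc1c(O)cc(O)c(OC)c1OC | intermediate
5 | 1,2,3-trimethoxy-4,6-bis(methoxymethoxy)benzene | COCOc1cc(OCOC)c(OC)c(OC)c1OC | intermediate
6 | [3,4,5-trimethoxy-2,6-bis(methoxymethoxy)phenyl]lithium (not isolated) | [Li]c1c(OCOC)c(OC)c(OC)c(OC)c1OCOC | intermediate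
7 | 2-iodo-4,5,6-trimethoxy-1,3-bis(methoxymethoxy)benzene | COCOc1c(I)c(OCOC)c(OC)c(OC)c1OC | intermediate
8 | methyl 3,5-dihydroxy-4-methoxybenzoate | COC(=O)c1cc(O)c(OC)c(O)c1 | starting material
9 | methyl 4-methoxy-3,5-bis(methoxymethoxy)benzoate | COCOc1cc(C(=O)OC)cc(OCOC)c1OC | intermediate
10 | methyl methoxyacetate | COCC(=O)OC | starting material
11 | methyl 2-methoxy-3-[4-methoxy-3,5-bis(methoxymethoxy)phenyl]-3-oxopropanoate (racemic) | COCOc1cc(C(=O)C(OC)C(=O)OC)cc(OCOC)c1OC | intermediate
12 | 2-methoxy-1-[4-methoxy-3,5-bis(methoxymethoxy)phenyl]ethan-1-one | COCC(=O)c1cc(OCOC)c(OC)c(OCOC)c1 | intermediate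
13 | carbon monoxide | [C-]#[O+] | starting material
14 | 2-methoxy-1-[4-methoxy-3,5-bis(methoxymethoxy)phenyl]-3-[3,4,5-trimethoxy-2,6-bis(methoxymethoxy)phenyl]propane-1,3-dione (racemic, enolisable) | COCOc1cc(C(=O)C(OC)C(=O)c2c(OCOC)c(OC)c(OC)c(OC)c2OCOC)cc(OCOC)c1OC | intermediate
15 | 1-(2,6-dihydroxy-3,4,5-trimethoxyphenyl)-3-(3,5-dihydroxy-4-methoxyphenyl)-2-methoxypropane-1,3-dione (racemic, not isolated) | COC(C(=O)c1cc(O)c(OC)c(O)c1)C(=O)c1c(O)c(OC)c(OC)c(OC)c1O | intermediate
16 | 2-(3,5-dihydroxy-4-methoxyphenyl)-2,5-dihydroxy-3,6,7,8-tetramethoxy-2,3-dihydro-4H-chromen-4-one (stereoisomer mixture, not isolated) | COC1C(=O)c2c(O)c(OC)c(OC)c(OC)c2OC1(O)c1cc(O)c(OC)c(O)c1 | intermediate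
17 | 5,3',5'-trihydroxy-3,6,7,8,4'-pentamethoxyflavone | COc1c(O)cc(-c2oc3c(OC)c(OC)c(OC)c(O)c3c(=O)c2OC)cc1O | target

**Totals and risks**

Total step count: 9. Longest linear sequence: 6 steps (steps 1, 2, 3, 4, 8, 9); the ring B branch (steps 5–7) joins at step 8.

Steps most likely to fail:

1. Step 8. Oxidative addition and acyl transfer at the doubly ortho-substituted, electron-rich iodide may be slow, so that protodeiodination, catalyst inhibition by CO or capture of the acylpalladium by the silylamide base could outrun the coupling. The fallback sets out from 5 (with ketone 12) and comes back at 14. Compound 5 is lithiated as in step 4 (n-BuLi, THF, 0 °C, aryllithium 6) and quenched with DMF, which should give 3,4,5-trimethoxy-2,6-bis(methoxymethoxy)benzaldehyde F1. Aldol addition of the lithium enolate of 12 (LiN(SiMe3)2, THF, −78 °C) to this aldehyde should give 3-hydroxy-2-methoxy-1-[4-methoxy-3,5-bis(methoxymethoxy)phenyl]-3-[3,4,5-trimethoxy-2,6-bis(methoxymethoxy)phenyl]propan-1-one F2 as a diastereomer mixture. Dess–Martin periodinane (NaHCO3, CH2Cl2, rt) then oxidises the benzylic alcohol to the diketone 14. This replaces the three-component coupling by aldol addition and oxidation and needs neither the iodide nor CO.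

2. Step 2. The second borylation may stall or give protodebromination, and the very electron-rich resorcinol may be over-oxidised during the peroxide stage. The fallback sets out from 2 and comes back at 4. Palladium-catalysed C–O coupling of both C–Br bonds with benzyl alcohol ([Pd(allyl)Cl]2, RockPhos, Cs2CO3, toluene, 90 °C) should give 1,5-bis(benzyloxy)-2,3,4-trimethoxybenzene F3, a stable ether that never meets an oxidant. Hydrogenolysis (H2, Pd/C, EtOAc, rt) then frees 4 under reducing conditions.

3. Step 6. Self-condensation of the methoxyacetate enolate may outpace acylation by the electron-rich benzoate, or the β-keto ester may undergo retro-Claisen cleavage on work-up. The fallback sets out from 9 and comes back at 12, so that step 7 is no longer needed. Ester 9 is converted with MeNHOMe·HCl and i-PrMgCl (THF, −20 °C → 0 °C) into N,4-dimethoxy-N-methyl-3,5-bis(methoxymethoxy)benzamide F4. Methoxymethyllithium (from Bu3SnCH2OMe and n-BuLi, THF, −78 °C) should add once to this Weinreb amide, whose chelated tetrahedral adduct collapses only on work-up, to give ketone 12 directly.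

**Further compounds**

F1 | step 8 | 3,4,5-trimethoxy-2,6-bis(methoxymethoxy)benzaldehyde | O=Cc1c(OCOC)c(OC)c(OC)c(OC)c1OCOC
F2 | step 8 | 3-hydroxy-2-methoxy-1-[4-methoxy-3,5-bis(methoxymethoxy)phenyl]-3-[3,4,5-trimethoxy-2,6-bis(methoxymethoxy)phenyl]propan-1-one (diastereomer mixture, racemic) | COCOc1cc(C(=O)C(OC)C(O)c2c(OCOC)c(OC)c(OC)c(OC)c2OCOC)cc(OCOC)c1OC
F3 | step 2 | 1,5-bis(benzyloxy)-2,3,4-trimethoxybenzene | COc1c(OCc2ccccc2)cc(OCc2ccccc2)c(OC)c1OC
F4 | step 6 | N,4-dimethoxy-N-methyl-3,5-bis(methoxymethoxy)benzamide | COCOc1cc(C(=O)N(C)OC)cc(OCOC)c1OC
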